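(The runs were generated by integration on assumed constants, noise included.)

| setting | larch | cedar | flask |
|---|---|---|---|
| substrate | 1.2 M | 1.2 M | 1.2 M |
| reagent | 0.90 equiv | 0.90 equiv | 0.900 equiv |
| free catalyst | 0.1 mol% | 0.15 mol% | 0.2 mol% |
| remark | run made earlier | run made earlier |  |

- larch (time / h: product / %, substrate / %): 0.667: 2.4, 97.2; 2.00: 7.0, 94.9; 3.00: 9.4, 90.5; 5.00: 11.2, 89.4; 8.00: 15.7, 84.6; 10.0: 17.2, 85.3; 12.0: 18.7, 81.0
- cedar (time / h: product / %, substrate / %): 0.667: 4.6, 95.6; 2.00: 8.9, 91.2; 3.00: 10.4, 88.2; 5.00: 12.5, 85.0; 8.00: 17.5, 79.1; 10.0: 20.7, 79.4; 12.0: 23.1, 77.6

(each reading ± 1 percentage point)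

- no earlier run changes the charge of reagent; that part of a forecast is a guess

1. apparent order in reagent when 30 % of the substrate are converted (percent change of the rate of making product for one percent more reagent charged)
2. factor on the rate of making product when 30 % of the substrate are converted if reagent is charged twice over

Substrate and reagent make product on a catalyst, and the cedar run held 1.50 times the catalyst of the larch run, yet by 12.0 h its product stood at a smaller multiple, 1.24, of the larch product. So catalyst did not simply multiply the rate.

Did depletion slow the larch run? I read the rate over its last 4.00 h as 4.67 times lower than over its first 2.00 h, while the substrate left was still 81.0 %. Depletion could not account for that, so I took the catalyst to be fading.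

What, then, does extra reagent do in the flask? Reagent is the limiting reagent here, so I worked with what is left. At 30 % conversion, 0.600 of the substrate charge remains as reagent. I kept 1.50, the leverage: the percent gain in reagent left for one percent more charged. Doubling the charge raises the reagent left 2.50 times. Taking the rate as proportional to reagent left, I reckoned an order of 1.50 and a factor of 2.50.

The forecast assumed a smaller power, 0.6, and gave 0.9 and 1.7, with the warning “Reagent was never varied, so its order is a guess”.

The flask gave an apparent order of 2.2 and a factor of 2.61.

    2 free catalyst ⇌ resting dimer (K = 520 M⁻¹, k = 0.0980 M⁻¹ s⁻¹)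
    reagent + catalyst intermediate A → catalyst intermediate B (k = 0.0990 M⁻¹ s⁻¹)
    substrate + free catalyst ⇌ catalyst intermediate A (K = 0.520 M⁻¹, k = 0.0280 M⁻¹ s⁻¹)
    2 free catalyst → spent catalyst (k = 0.130 M⁻¹ s⁻¹)
    catalyst intermediate B → free catalyst + product (k = 0.130 s⁻¹)

The flask's apparent order of 2.2 stood 1.49 times above the leverage, yet reagent enters the scheme through a single first-order step, so the excess is no higher power of reagent. The reverse step, catalyst intermediate A to substrate + free catalyst, has the largest single effect on that order, though it is not the whole reason: the same flask without it has an apparent order of −0.021, lower than the 0.68 of the same flask without the pairing of free catalyst into spent catalyst, which is another part. The flask needed 23.7 h to reach 30 % conversion, and spent catalyst already held 91.9 % of the catalyst at 15.0 h.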